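- 7.62 to one: that is starting material over target at 8.00 min in the south-east run, which is the very flask asked about, and the reckoning for this flask grows from it.

- south-east: starting material 0.50 mM; reagent in the second phase 1.2 equiv; the very flask that is asked about, followed so far
- flask: starting material 0.50 mM; reagent in the second phase 1.20 equiv; time 20 min; volume of the second phase over the first 2.0

- south-east (time / min: target / %, starting material / %): 1.00: 4.3, 93.1; 2.00: 9.1, 84.5; 4.00: 11.3, 70.7; 8.00: 6.4, 48.8

(standard deviation of a reading: 0.5 percentage points)

- the best time, 20 min at the latest, for target
- the amount of target, in percent of the starting material charged, at that time
- earliest time at which at least nineteen twentieths of that best amount are there, in min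
- latest time at which they still are, in min

- in the second phase: reagent in the second phase; everything else is in the first
- charges count per volume of the first phase; a concentration in a rate is the amount of a species over the volume of its own phase; every rate counts per litre of the first phase
- the earlier runs hold the two phases in the same ratio of volumes as the flask asked about
- a reading or a percentage of target counts all its forms, free or not

- First the main step by itself, starting material to target. Between 4.00 min and 8.00 min, starting material falls with a pseudo-first-order constant k_A of 0.0927 min⁻¹. This step by itself would put target at 51.2% at 8.00 min, but the reading is 6.4%.
- Now one more process, the loss of target. This reckoning takes target at 8.00 min in the south-east run as a quasi-steady state, made about as fast as it is lost, an assumption that gives k_A·c(starting material) = k_loss·c(target). That gives k_loss, the turnover constant of target, the number of turnovers of target per minute, as k_A times the ratio: 0.707 min⁻¹, faster than k_A. Two such steps in a row peak at 3.31 min with 9.65%.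
- Then the rest. At 4.00 min that curve gives 9.53%, yet the reading is 11.3%, higher by 1.8 percentage points against a scatter of 0.5 points. The two-step curve thus runs below that reading, so this reckoning commits to a later, higher peak: about 4.00 min and about 11.3%.
- The forecast differs: 11.7% at 3.4 min, with the window from 2.7 min to 4.1 min, on the grounds that “Loss to other products accelerates”.
- The flask gives 11.4% at 4.40 min, with the window from 3.27 min to 5.59 min.

    reagent in the reaction phase ⇌ reagent in the second phase, rate k1*([reagent in the reaction phase] - [reagent in the second phase]/K1) per volume of the first phase (partition coefficient = 2.30, kL = 0.0160 s⁻¹)
    starting material + reagent in the reaction phase → target (k = 30.0 M⁻¹ s⁻¹)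
    crystals ⇌ target, rate k3*(cs3 - [target]) while solid is left; crystals form when [target] > cs3 (solubility = 0.0440 mM, k = 4.60 s⁻¹)
    target → over-reaction product (k = 0.0120 s⁻¹)

- Dissolved target has a half-life of 0.96 min by the step to over-reaction product alone, short against the 20 min allowed, and at 20.0 min this flask holds 76.6% over-reaction product and 1.96% target. At 4.25 min the made-to-used ratio of dissolved target is 1.00, while crystals, counted in target, stand at 2.55% at 4.40 min and 0% at 10.0 min.
- On this flask at 10.0 min, the ratio k_A/k_loss set against 41.7% starting material gives 5.47% target, and the flask holds 5.44%.
- The neighbour with 0.20 mM starting material keeps 41% of it at 20 min, so its own average k_A is 0.0441 min⁻¹, and k_loss then gives 2.58% target. That neighbour is computed to hold 2.22% target at 20.0 min.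

(All runs are calculated for substances that don't exist, noise included.)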